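Numbering: C1 ketone, C2=C3(CH3), C4/C11 cyclobutane CH on C3/C1, C5 cyclobutane CH on C6Me2, C7/C9 ester carbinols, C8 CH2, C10 methylated cyclobutane carbon. The seven-membered ring joins C5 and C10, which face each other across the cyclobutane, on the side away from the C1–C3 bridge. Cutting C5–C6 and C9–C10 thus gives a bicyclo[1.1.0]butane with C4 and C11 tied by C1–C3, plus a C6–C9 bromo enone. One radical annulation spends the C5–C10 bond, closes the cycloheptanone and fixes C5 and C10. The precursor is enantiopure 1,3-dimethyltricyclo[4.1.0.0(2,7)]hept-3-ene, reached through a bridgehead sulfoxide. C9–O, C7–O and the C1 ketone follow by catalyst-controlled borylation, Evans–Tishchenko reduction and allylic oxidation.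

Key step: step 8

Remarks on the chemistry
* The stereodescriptors of the bicyclobutane and of the tricycle agree with the target: the hydrocarbon needed is (1R,2R,6R,7R), and C7 and C9 are both R and 1,3-anti.
* The ring closure creates C9 over a cyclobutane whose two sides differ only in the distant C1 and C3, so no facial bias is expected there. The ether oxygen is therefore carried as OMe, expelled after the closure, and C9–O is set afterwards by a chiral copper catalyst.
* A volatile hydrocarbon cannot be resolved directly. Its one bridgehead C–H is used to attach an enantiopure sulfinyl group, which is later removed without trace.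
* The racemic compounds of steps 2 to 4 are written without stereodescriptors; their relative configuration is fixed by the ring fusion.

Step 1
Reactants: 1 m-xylene
Product: 2 1,5-dimethylcyclohexa-1,4-diene
Conditions: Li, NH3 (l), t-BuOH, THF, −78 to −33 °C
Reagents that add atoms: none
Why: Birch reduction: the dissolved metal reduces the arene to the 1,4-diene that keeps both methyl groups on the double bonds, and tert-butanol as proton source avoids isomerisation to the conjugated diene.

Step 2
Reactants: 2 1,5-dimethylcyclohexa-1,4-diene, 3 bromoform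
Product: 4 rac-7,7-dibromo-1,3-dimethylbicyclo[4.1.0]hept-3-ene
Conditions: KOt-Bu, pentane, −20 to 0 °C, 2 in excess
Reagents that add atoms: none
Why: Dibromocarbene, made from bromoform by α-elimination, adds in a [2+1] cycloaddition to one of the two equivalent electron-rich trisubstituted double bonds, the diene being used in excess so that the mono-adduct with its necessarily cis-fused cyclopropane dominates.

Step 3
Reactants: 4 rac-7,7-dibromo-1,3-dimethylbicyclo[4.1.0]hept-3-ene
Product: 5 rac-1,3-dimethyltricyclo[4.1.0.0(2,7)]hept-3-ene
Conditions: MeLi, Et2O, −78 to 0 °C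
Reagents that add atoms: none
Why: Bromine–lithium exchange and loss of LiBr give the cyclopropylidene carbenoid, whose 1,3-insertion into the syn C–H of the ring methylene between C10 and C3 builds the bicyclobutane (the established carbenoid route to tricyclo[4.1.0.0(2,7)]heptanes); insertion into the other allylic methylene gives an isomer that is carried along and removed as its sulfoxide in step 4.

Step 4
Reactants: 5 rac-1,3-dimethyltricyclo[4.1.0.0(2,7)]hept-3-ene
Product: 7 1,3-dimethyl-7-[(S)-p-tolylsulfinyl]tricyclo[4.1.0.0(2,7)]hept-3-ene (the diastereomer whose carbon skeleton has the configuration of the target), via rac-7-lithio-1,3-dimethyltricyclo[4.1.0.0(2,7)]hept-3-ene 6 (not isolated)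
Conditions: n-BuLi, TMEDA, Et2O–hexane, rt; added to (1R,2S,5R)-menthyl (S)-p-toluenesulfinate, THF, −78 °C; chromatography, then crystallisation
Reagents that add atoms: (1R,2S,5R)-menthyl (S)-4-methylbenzenesulfinate, CC(C)[C@@H]1CC[C@@H](C)C[C@H]1O[S@](=O)c1ccc(C)cc1
Why: The bridgehead C–H of the bicyclobutane is the most acidic site and is lithiated selectively, and the Andersen sulfoxide synthesis (substitution at sulfur with inversion) then turns the racemate into two diastereomeric, UV-active sulfoxides that are separated together with the regioisomers from step 3, the sulfur centre serving as internal reference for an X-ray assignment.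

Step 5
Reactants: 7 1,3-dimethyl-7-[(S)-p-tolylsulfinyl]tricyclo[4.1.0.0(2,7)]hept-3-ene
Product: 9 (1R,2R,6R,7R)-1,3-dimethyltricyclo[4.1.0.0(2,7)]hept-3-ene, via enantiopure 7-lithio-1,3-dimethyltricyclo[4.1.0.0(2,7)]hept-3-ene 8 (not isolated)
Conditions: t-BuLi, THF, −78 °C; then MeOH
Reagents that add atoms: none
Why: Sulfoxide–lithium exchange with t-BuLi regenerates the bridgehead lithium compound, which cannot invert inside the tricycle, and methanol protonates it, so that the hydrocarbon is released as a single enantiomer.

Step 6
Reactants: 10 3-methylbutan-2-one, 11 ethyl formate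
Product: 13 (E)-1-methoxy-4-methylpent-1-en-3-one, via sodium 4-methyl-3-oxopent-1-en-1-olate 12 (not isolated)
Conditions: NaH, Et2O, 0 °C to rt; then Me2SO4, DMF, rt
Reagents that add atoms: dimethyl sulfate, COS(=O)(=O)OC
Why: Crossed Claisen formylation takes place at the methyl group because only that product forms a stabilised enolate, and the hard electrophile dimethyl sulfate alkylates this enolate on oxygen to the more stable (E)-β-methoxy enone.

Step 7
Reactants: 13 (E)-1-methoxy-4-methylpent-1-en-3-one
Product: 15 (E)-4-bromo-1-methoxy-4-methylpent-1-en-3-one, via (E)-1-methoxy-4-methyl-3-(trimethylsilyloxy)penta-1,3-diene 14 (not isolated)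
Conditions: TMSOTf, Et3N, CH2Cl2, 0 °C; then NBS, THF, −78 °C
Reagents that add atoms: N-bromosuccinimide, O=C1CCC(=O)N1Br
Why: The only enolisable position is the isopropyl CH, so soft enolisation gives the cross-conjugated 2-silyloxy diene, which N-bromosuccinimide brominates at the silyl enol ether terminus C6 as other electrophiles do with dienes of this type, leaving the vinylogous ester intact.

Step 8
Reactants: 9 (1R,2R,6R,7R)-1,3-dimethyltricyclo[4.1.0.0(2,7)]hept-3-ene, 15 (E)-4-bromo-1-methoxy-4-methylpent-1-en-3-one
Product: 17 tricyclic dienone (C7 ketone; C8=C9 and C2=C3 double bonds; H on C5 and CH3 on C10 syn to the C1–C3 bridge), via tricyclic 9-methoxy C7 ketone 16 (not isolated)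
Conditions: Ir(ppy)3 (1 mol %), Hantzsch ester (1.5 equiv), 2,6-lutidine, 15 (1.5 equiv, slow addition), MeCN, 450 nm LEDs, rt; then DBU, 50 °C
Reagents that add atoms: none
Why: Proposed new method: photoexcited Ir(ppy)3 reduces the C–Br bond of 15, the tertiary, electrophilic α-keto radical at C6 attacks the unsubstituted bridgehead C5 of 9 and cleaves the strained central bond, the tertiary cyclobutyl radical at C10 closes the cycloheptanone by 7-endo-trig addition to C9 (the β-carbon of the methoxy enone), and the C8 radical takes a hydrogen atom from the dihydropyridine; DBU then expels methanol from 16. The closest known reactions are radical strain-release additions to bicyclo[1.1.0]butanes, their stepwise formal cycloadditions to bicyclo[n.1.1]alkanes, and endo-selective closures of radicals onto tethered vinyl ketones. C5 and C10 are set by topology: the four-carbon chain can bridge them only when both new bonds lie on the face opposite the C1–C3 bridge, so any tricycle formed carries H on C5 and CH3 on C10 syn to that bridge, with the absolute configuration of 9. The step therefore needs the C6 radical to enter at C5 over the convex face; rear-side entry, the usual trajectory in radical openings of this ring system, would press the tertiary carbon against C1H2 and the C2=C3 bond and leads to an adduct that cannot cyclise. Attack at C5 and not at C10 is secured by the free bridgehead and the tertiary radical it leaves, and 7-endo over 6-exo closure by the polarity of the enone. C9 is formed without facial bias and is not relied on, since it becomes sp2 again in 17.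

Step 9
Reactants: 17 tricyclic dienone
Product: 19 (9R)-9-hydroxy tricyclic C7 ketone, via 9-(pinacolatoboryl) tricyclic C7 ketone 18 (not isolated)
Conditions: CuCl, NaOt-Bu, Taniaphos ligand (the antipode that gives 9R), B2pin2, MeOH, THF, rt; then NaBO3·4H2O, THF–H2O
Reagents that add atoms: sodium perborate, [Na+].[Na+].O[B-]1(O)OO[B-](O)(O)OO1
Why: Copper-catalysed conjugate borylation: the chiral bisphosphine–copper boryl complex adds to the cis-enone at C9 under catalyst control (the substrate has no facial bias of its own), methanol protonates the copper enolate, and perborate oxidises C–B to C–O with retention to give the 9R alcohol.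

Step 10
Reactants: 19 (9R)-9-hydroxy tricyclic C7 ketone, 20 (E)-2-methylbut-2-enal
Product: 21 (7R,9R)-7-hydroxy 9-tiglate
Conditions: SmI2 (0.3 equiv), THF, −10 °C
Reagents that add atoms: none
Why: Evans–Tishchenko reduction: the C9 hydroxyl forms a hemiacetal with the aldehyde, and a samarium-bridged six-membered transition state transfers its hydride to C7 from the side of O9, which gives the C9 tiglate and the C7 alcohol in the 1,3-anti (7R,9R) arrangement and leaves the two oxygens differentiated.

Step 11
Reactants: 21 (7R,9R)-7-hydroxy 9-tiglate, 22 3-methylbut-2-enoyl chloride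
Product: 23 (7R,9R)-9-tiglate 7-senecioate with C1 still CH2
Conditions: pyridine, DMAP (cat.), CH2Cl2, 0 °C
Reagents that add atoms: none
Why: Acylation of the hindered C7 alcohol with the acid chloride under DMAP catalysis, with pyridine as the only base so that no vinylketene forms and the senecioyl double bond stays conjugated, and at low temperature to keep the C9 tiglate from migrating.

Step 12
Reactants: 23 (7R,9R)-9-tiglate 7-senecioate
Product: 24 CNP0277258.1
Conditions: CrO3, 3,5-dimethylpyrazole, CH2Cl2, −20 °C
Reagents that add atoms: chromium trioxide, O=[Cr](=O)=O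
Why: Allylic oxidation with the chromium trioxide–3,5-dimethylpyrazole complex converts the ring methylene C1, the only allylic CH2 of the electron-rich C2=C3 bond, into the ketone as in the oxidation of α-pinene-type alkenes to verbenone-type enones, the bridgehead C4–H being unable to conjugate and the two ester double bonds being electron-poor.

Compound list
1 | m-xylene | Cc1cccc(C)c1 | starting material
2 | 1,5-dimethylcyclohexa-1,4-diene | CC1=CCC=C(C)C1 | intermediate
3 | bromoform | BrC(Br)Br | starting material
4 | rac-7,7-dibromo-1,3-dimethylbicyclo[4.1.0]hept-3-ene (cis-fused) | CC1=CCC2C(Br)(Br)C2(C)C1 | intermediate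
5 | rac-1,3-dimethyltricyclo[4.1.0.0(2,7)]hept-3-ene | CC1=CCC2C3C1C23C | intermediate
6 | rac-7-lithio-1,3-dimethyltricyclo[4.1.0.0(2,7)]hept-3-ene | CC1=CCC2C3([Li])C1C23C | intermediate
7 | 1,3-dimethyl-7-[(S)-p-tolylsulfinyl]tricyclo[4.1.0.0(2,7)]hept-3-ene, carbon skeleton configured as in 9 | CC1=CC[C@@H]2[C@]3([S@@](=O)c4ccc(C)cc4)[C@H]1[C@]23C | intermediate
8 | enantiopure 7-lithio-1,3-dimethyltricyclo[4.1.0.0(2,7)]hept-3-ene | CC1=CC[C@@H]2[C@]3([Li])[C@H]1[C@]23C | intermediate
9 | (1R,2R,6R,7R)-1,3-dimethyltricyclo[4.1.0.0(2,7)]hept-3-ene | CC1=CC[C@@H]2[C@@H]3[C@H]1[C@]23C | intermediate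
10 | 3-methylbutan-2-one | CC(C)C(C)=O | starting material
11 | ethyl formate | CCOC=O | starting material
12 | sodium (Z)-4-methyl-3-oxopent-1-en-1-olate | [Na+].[O-]/C=C\C(=O)C(C)C | intermediate
13 | (E)-1-methoxy-4-methylpent-1-en-3-one | CO/C=C/C(=O)C(C)C | intermediate
14 | (E)-1-methoxy-4-methyl-3-(trimethylsilyloxy)penta-1,3-diene | CO/C=C/C(O[Si](C)(C)C)=C(C)C | intermediate
15 | (E)-4-bromo-1-methoxy-4-methylpent-1-en-3-one | CO/C=C/C(=O)C(C)(C)Br | intermediate
16 | tricyclic C7 ketone, C9 methyl ether (both C9 epimers), C2=C3 alkene, H on C5 and CH3 on C10 syn to the C1–C3 bridge | COC1CC(=O)C(C)(C)[C@@H]2[C@H]3CC=C(C)[C@@H]2[C@]31C | intermediate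
17 | tricyclic dienone: C7 ketone, C8=C9 and C2=C3 double bonds | C1=CC(=O)C(C)(C)[C@@H]2[C@H]3CC=C(C)[C@@H]2[C@]31C | intermediate
18 | (9R)-9-(pinacolatoboryl) tricyclic C7 ketone | CC1(C)OB(OC1(C)C)[C@@H]1CC(=O)C(C)(C)[C@@H]2[C@H]3CC=C(C)[C@@H]2[C@]31C | intermediate
19 | (9R)-9-hydroxy tricyclic C7 ketone | O[C@@H]1CC(=O)C(C)(C)[C@@H]2[C@H]3CC=C(C)[C@@H]2[C@]31C | intermediate
20 | (E)-2-methylbut-2-enal | C/C=C(\C)C=O | starting material
21 | (7R,9R)-7-hydroxy 9-tiglate, C2=C3 alkene, C1 CH2 | C/C=C(\C)C(=O)O[C@@H]1C[C@@H](O)C(C)(C)[C@@H]2[C@H]3CC=C(C)[C@@H]2[C@]31C | intermediate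
22 | 3-methylbut-2-enoyl chloride | CC(C)=CC(Cl)=O | starting material
23 | (7R,9R)-9-tiglate 7-senecioate, C2=C3 alkene, C1 CH2 | C/C=C(\C)C(=O)O[C@@H]1C[C@@H](OC(=O)C=C(C)C)C(C)(C)[C@@H]2[C@H]3CC=C(C)[C@@H]2[C@]31C | intermediate
24 | CNP0277258.1 | C/C=C(\C)C(=O)O[C@@H]1C[C@@H](OC(=O)C=C(C)C)C(C)(C)[C@@H]2[C@H]3C(=O)C=C(C)[C@@H]2[C@]31C | target

Total step count: 12. Longest linear sequence: 10 steps (steps 1 to 5, then 8 to 12).

Steps most likely to fail

Step 8. The C6 radical may enter C5 from the rear of the central bond instead of over the convex face. That adduct has the chain syn to the C1–C3 bridge, cannot close the ring, and is simply reduced at C10. Further losses may come from reduction of the C6 or C10 radical before it forms its C–C bond, and from addition of the α-keto radical to the enol ether bond of a second molecule of 15. The fallback uses known chemistry only, sets out from 10 and comes back at 17. The lithium enolate of 10 (LDA, THF, −78 °C, kinetic deprotonation at the methyl group) is alkylated with methyl (2E,6E)-8-bromo-3,7-dimethylocta-2,6-dienoate to give methyl (2E,6E)-3,7,11-trimethyl-10-oxododeca-2,6-dienoate F1. LiOH gives (2E,6E)-3,7,11-trimethyl-10-oxododeca-2,6-dienoic acid F2 and oxalyl chloride its acid chloride F3. Triethylamine in refluxing toluene then brings about the intramolecular ketene–alkene [2+2] cycloaddition across the 6,7-double bond, a known entry to bicyclo[3.1.1]hept-2-en-6-ones. It should give the racemic cyclobutanone F4 with the C10 methyl syn to the C1–C3 bridge, as follows from the E double bond. The more substituted trimethylsilyl enol ether F5 (TMSCl, NaI, Et3N) closes C5–C6 by Mukaiyama aldol addition to the strained ketone (BF3·OEt2) to give the tertiary alcohol F6; the chain can reach C5 only from the side away from the bridge. The methyl oxalate F7 (methyl chlorooxoacetate, DMAP) is deoxygenated with Bu3SnH and AIBN to the saturated tricyclic ketone F8, which is resolved on a chiral stationary phase and dehydrogenated with IBX to 17.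

Step 3. The carbenoid may insert mainly into the other allylic methylene (C1–H), which lies next to the unsubstituted cyclopropane carbon and is activated by a tertiary allylic terminus, so that 5 becomes the minor isomer. The fallback sets out from 3 and comes back at 5. 3-Methylcyclohex-2-enone is treated with MeLi and the alkoxide is silylated in the same flask (Et3SiCl) to give triethyl[(1,3-dimethylcyclohex-2-en-1-yl)oxy]silane F9. Dibromocarbene from 3 (KOt-Bu, pentane) gives the dibromocyclopropane F10, in which the future C3 carries no hydrogen, so the carbenoid made with MeLi can insert only into the C11 methylene and should give the silyloxy bicyclobutane F11. TBAF frees the tertiary alcohol F12, and its S-methyl xanthate F13 (NaH, CS2, MeI) is pyrolysed in a Chugaev syn-elimination, which avoids a cation next to the bicyclobutane. The exocyclic-methylene isomer F14 formed beside 5 is moved into the ring with KOt-Bu in DMSO, and 5 then enters step 4.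

Step 10. Hemiacetal formation and hydride transfer to the neopentyl C7 ketone may be too slow with an α-branched unsaturated aldehyde, so that aldehyde self-condensation or acyl migration takes over. The fallback sets out from 19 and comes back at 21. 19 is acylated with tiglic anhydride and a catalytic amount of Sc(OTf)3 (acidic conditions, no β-elimination) to the β-tigloyloxy ketone F15. The C7 ketone is then reduced with catecholborane and the (S)-Me-CBS oxazaborolidine, which distinguishes the quaternary C6 from the C8 methylene and should give the 7R alcohol 21.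

Further compounds
F1 | step 8 | methyl (2E,6E)-3,7,11-trimethyl-10-oxododeca-2,6-dienoate | COC(=O)/C=C(\C)CC/C=C(\C)CCC(=O)C(C)C
F2 | step 8 | (2E,6E)-3,7,11-trimethyl-10-oxododeca-2,6-dienoic acid | OC(=O)/C=C(\C)CC/C=C(\C)CCC(=O)C(C)C
F3 | step 8 | (2E,6E)-3,7,11-trimethyl-10-oxododeca-2,6-dienoyl chloride | ClC(=O)/C=C(\C)CC/C=C(\C)CCC(=O)C(C)C
F4 | step 8 | rac-2,7-dimethyl-7-(4-methyl-3-oxopentyl)bicyclo[3.1.1]hept-2-en-6-one, 7-CH3 syn to the C2–C4 bridge (enantiomer of the target series drawn) | CC(C)C(=O)CC[C@]1(C)[C@@H]2C(=O)[C@H]1CC=C2C
F5 | step 8 | trimethylsilyl enol ether of F4 at the isopropyl ketone (racemate) | CC(C)=C(O[Si](C)(C)C)CC[C@]1(C)[C@@H]2C(=O)[C@H]1CC=C2C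
F6 | step 8 | tricyclic 5-hydroxy C7 ketone, C8 and C9 CH2 (racemate) | C1CC(=O)C(C)(C)[C@]2(O)[C@H]3CC=C(C)[C@@H]2[C@]31C
F7 | step 8 | methyl oxalate of F6 (racemate) | C1CC(=O)C(C)(C)[C@]2(OC(=O)C(=O)OC)[C@H]3CC=C(C)[C@@H]2[C@]31C
F8 | step 8 | tricyclic C7 ketone, C8 and C9 CH2, C2=C3 alkene (racemate, then resolved) | C1CC(=O)C(C)(C)[C@@H]2[C@H]3CC=C(C)[C@@H]2[C@]31C
F9 | step 3 | triethyl[(1,3-dimethylcyclohex-2-en-1-yl)oxy]silane (racemate) | CC1=CC(C)(O[Si](CC)(CC)CC)CCC1
F10 | step 3 | 7,7-dibromo-1,5-dimethyl-5-(triethylsilyloxy)bicyclo[4.1.0]heptane (racemate, both carbinol epimers) | CC12CCCC(C)(O[Si](CC)(CC)CC)C1C2(Br)Br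
F11 | step 3 | 1,3-dimethyl-3-(triethylsilyloxy)tricyclo[4.1.0.0(2,7)]heptane (racemate, both carbinol epimers) | CC1(O[Si](CC)(CC)CC)CCC2C3C1C23C
F12 | step 3 | 1,3-dimethyltricyclo[4.1.0.0(2,7)]heptan-3-ol (racemate, both carbinol epimers) | CC1(O)CCC2C3C1C23C
F13 | step 3 | O-(1,3-dimethyltricyclo[4.1.0.0(2,7)]hept-3-yl) S-methyl dithiocarbonate (racemate) | CSC(=S)OC1(C)CCC2C3C1C23C
F14 | step 3 | rac-1-methyl-3-methylidenetricyclo[4.1.0.0(2,7)]heptane | C=C1CCC2C3C1C23C
F15 | step 10 | (9R)-9-tigloyloxy tricyclic C7 ketone | C/C=C(\C)C(=O)O[C@@H]1CC(=O)C(C)(C)[C@@H]2[C@H]3CC=C(C)[C@@H]2[C@]31C
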